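**Strategy.** Everything rests on the C4–C5 disconnection. C4, the tertiary carbinol carbon bearing the isopropyl group, is bonded to C5, the ring-fusion CH that sits between the quaternary C1 and the oxygenated C6 of the seven-membered ring. With C6 as a ketone, C5 can be a keto-carbene that has no β-hydrogen, and the carbinol C4–H lies 1,5 to it. One rhodium-catalysed C–H insertion therefore forms C4–C5, closes the five-membered ring (C1–C2–C3–C4–C5), turns a catalytically made secondary silyl ether into the tertiary carbinol with retention and sets C5. Its precursor is a 2-diazo-3,6-dimethylcyclohept-5-enone whose C3 (daucane C1) carries a 3-silyloxy-4-methylpentyl chain.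

Key step: step 11

Remark on the chemistry: daucane numbering is used (C1 quaternary fusion carbon with CH3, C4 carbinol, C5 fusion CH, C6 ester carbon, C8/C9 epoxide carbons) and β is the face of the C1 methyl; the SMILES is read as 1R,4R,5S,6R,8R,9S, i.e. 4-OH and 6-acyloxy both β, H5 α, epoxide oxygen α, and the route is built for exactly this arrangement.

## Route

Step 1
Reactants: 1 2,5-dimethylphenol; 2 tert-butyldimethylsilyl chloride
Product: 3 tert-butyl(2,5-dimethylphenoxy)dimethylsilane
Conditions: imidazole, DMF, rt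
Reagents that add atoms: tert-butyldimethylsilyl chloride, CC(C)(C)[Si](C)(C)Cl
Why: Imidazole-mediated silylation of the phenol gives an aryl silyl ether bulky enough to survive dissolving-metal reduction.

Step 2
Reactants: 3 tert-butyl(2,5-dimethylphenoxy)dimethylsilane
Product: 4 tert-butyl[(2,5-dimethylcyclohexa-1,4-dien-1-yl)oxy]dimethylsilane
Conditions: Li, NH3(l), THF, t-BuOH, −78 to −33 °C; NH4Cl quench
Reagents that add atoms: none
Why: Birch reduction leaves the three donor substituents on the two remaining double bonds, so the arene is delivered directly as the regiodefined tetrasubstituted silyl enol ether.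

Step 3
Reactants: 4 tert-butyl[(2,5-dimethylcyclohexa-1,4-dien-1-yl)oxy]dimethylsilane; 5 diiodomethane
Product: 6 racemic tert-butyl[(3,6-dimethylbicyclo[4.1.0]hept-3-en-1-yl)oxy]dimethylsilane
Conditions: Et2Zn, CH2I2, CH2Cl2, 0 °C to rt
Reagents that add atoms: diiodomethane, ICI
Why: Simmons–Smith cyclopropanation is chemoselective for the electron-rich silyl enol ether double bond over the trisubstituted alkene; the product is racemic, which does not matter because both ring stereocentres vanish in step 4.

Step 4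
Reactants: 6 racemic tert-butyl[(3,6-dimethylbicyclo[4.1.0]hept-3-en-1-yl)oxy]dimethylsilane
Product: 8 3,6-dimethylcyclohepta-2,5-dien-1-one, via β-chloro ketone 7 (not isolated)
Conditions: FeCl3, DMF, 0 °C to rt; then NaOAc, MeOH, rt
Reagents that add atoms: none
Why: Oxidative ring expansion of a siloxycyclopropane: FeCl3 cleaves the Si–O bond and oxidises the ferric cyclopropoxide by one electron, β-scission of the internal bond gives the ring-expanded tertiary radical that is chlorinated, and mild acetate-mediated E1cB elimination gives the enone while the remote double bond stays out of conjugation.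

Step 5
Reactants: 9 methyl 4-methyl-3-oxopentanoate
Product: 10 methyl (3R)-3-hydroxy-4-methylpentanoate
Conditions: H2 (50 atm), RuCl2[(S)-BINAP] (0.1 mol %), MeOH, 50 °C
Reagents that add atoms: none
Why: Noyori asymmetric hydrogenation of the β-keto ester through the ruthenium chelate sets the carbinol centre; the (S)-BINAP complex gives the 3R alcohol (R because isopropyl outranks CH2CO2Me).

Step 6
Reactants: 10 methyl (3R)-3-hydroxy-4-methylpentanoate; 11 chlorotriethylsilane
Product: 12 methyl (3R)-4-methyl-3-(triethylsilyloxy)pentanoate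
Conditions: imidazole, CH2Cl2, 0 °C to rt
Reagents that add atoms: chlorotriethylsilane, CC[Si](CC)(CC)Cl
Why: Imidazole-mediated silylation; the triethylsilyl ether activates the carbinol C–H for the later insertion, tolerates hydride, organometallic and carbene chemistry, and can still be removed from a hindered tertiary position.

Step 7
Reactants: 12 methyl (3R)-4-methyl-3-(triethylsilyloxy)pentanoate
Product: 13 (3R)-4-methyl-3-(triethylsilyloxy)pentan-1-ol
Conditions: DIBAL-H (2.2 equiv), CH2Cl2, −78 to 0 °C; Rochelle salt work-up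
Reagents that add atoms: none
Why: Hydride reduction of the ester to the primary alcohol at low temperature leaves the secondary silyl ether and its stereocentre untouched.

Step 8
Reactants: 13 (3R)-4-methyl-3-(triethylsilyloxy)pentan-1-ol; 14 carbon tetrabromide
Product: 15 {[(3R)-1-bromo-4-methylpentan-3-yl]oxy}triethylsilane
Conditions: CBr4, PPh3, imidazole, CH2Cl2, 0 °C
Reagents that add atoms: carbon tetrabromide, BrC(Br)(Br)Br
Why: Appel reaction converts the primary alcohol into the bromide under neutral conditions that spare the silyl ether.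

Step 9
Reactants: 15 {[(3R)-1-bromo-4-methylpentan-3-yl]oxy}triethylsilane; 8 3,6-dimethylcyclohepta-2,5-dien-1-one; 16 chlorotrimethylsilane
Product: 19 trimethyl({(3R)-3,6-dimethyl-3-[(3R)-4-methyl-3-(triethylsilyloxy)pentyl]cyclohepta-1,5-dien-1-yl}oxy)silane, via Grignard reagent 17 (not isolated), via bromomagnesium enolate 18 (not isolated)
Conditions: Mg, Et2O, reflux; then slow addition to 8, Cu(OTf)2 (3 mol %), chiral C2-symmetric 4,5-diphenylimidazolinium chloride (NHC precursor, 4 mol %), Et2O, −30 °C; then TMSCl, Et3N, DMPU, −30 °C to rt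
Reagents that add atoms: chlorotrimethylsilane, C[Si](C)(C)Cl
Why: Copper-catalysed asymmetric conjugate addition of the Grignard reagent to the β-methyl enone creates the C1 quaternary centre under catalyst control (ligand antipode chosen for alkyl delivery to the Re face of C3, giving R; the remote carbinol centre does not interfere), and O-silylation of the magnesium enolate fixes the C5=C6 enol ether, a regiochemistry that enolisation of the ketone (which prefers the allylic C7 methylene) could not give.

Step 10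
Reactants: 19 trimethyl({(3R)-3,6-dimethyl-3-[(3R)-4-methyl-3-(triethylsilyloxy)pentyl]cyclohepta-1,5-dien-1-yl}oxy)silane; 20 2,2,2-trifluoroethyl trifluoroacetate; 21 4-acetamidobenzenesulfonyl azide
Product: 24 (3R)-2-diazo-3,6-dimethyl-3-[(3R)-4-methyl-3-(triethylsilyloxy)pentyl]cyclohept-5-en-1-one, via lithium enolate 22 (not isolated), via trifluoroacetyl ketone 23 (not isolated)
Conditions: MeLi, THF, 0 °C; CF3CO2CH2CF3, −78 °C; aq. NH4Cl work-up; then 4-acetamidobenzenesulfonyl azide, Et3N, H2O (1 equiv), MeCN, rt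
Reagents that add atoms: 4-acetamidobenzenesulfonyl azide, CC(=O)Nc1ccc(cc1)S(=O)(=O)N=[N+]=[N-]
Why: Methyllithium cleaves the trimethylsilyl enol ether to the regiodefined lithium enolate, C-trifluoroacetylation activates C5 alone, and detrifluoroacetylative (deacylative Regitz-type) diazo transfer puts the diazo group on C5 and not on the more acidic C7.

Step 11
Reactants: 24 (3R)-2-diazo-3,6-dimethyl-3-[(3R)-4-methyl-3-(triethylsilyloxy)pentyl]cyclohept-5-en-1-one
Product: 25 (3R,3aR,8aR)-6,8a-dimethyl-3-(propan-2-yl)-3-(triethylsilyloxy)-2,3,3a,5,8,8a-hexahydroazulen-4(1H)-one (trans-fused 4β-triethylsilyloxy-5α-dauc-8-en-6-one)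
Conditions: Rh2(OAc)4 (1 mol %), CH2Cl2, rt, slow addition at high dilution
Reagents that add atoms: none
Why: Rh2(OAc)4 decomposes the diazo ketone to an electrophilic rhodium keto-carbene at C5, which cannot collapse by 1,2-hydride shift because C1 is quaternary, and which inserts into the C4–H bond in a concerted, three-centre, hydride-transfer-like event. The closest known reaction type is the dirhodium-catalysed intramolecular 1,5 C–H insertion of α-alkyl-α-diazo ketones into C–H bonds activated by an adjacent ether oxygen, which goes with retention. The cyclopentane (C1–C2–C3–C4–C5) closes by 1,5-insertion through a five-membered cyclic transition state in which the tether carbon C2 lies near the carbene plane. C4 becomes the tertiary carbinol with retention, so its configuration is the one fixed in step 5; C5 is controlled by the C1 quaternary centre, because with C2 in the carbene plane the C1 methyl is pseudo-axial and the C4–H bond reaches the carbene from the opposite face, placing H5 anti to that methyl (trans fusion, which also keeps C6 away from the isopropyl group). The step needs site selectivity for C4–H, which the five-membered transition state and the silyloxy activation secure (the isopropyl methine would need a six-membered transition state and is inductively deactivated, and the ring alkene is out of reach), and it needs the trans fusion kinetically, since a later base equilibration at C5 would pull the C8=C9 double bond into conjugation.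

Step 12
Reactants: 25 (3R,3aR,8aR)-6,8a-dimethyl-3-(propan-2-yl)-3-(triethylsilyloxy)-2,3,3a,5,8,8a-hexahydroazulen-4(1H)-one
Product: 26 (3R,3aS,4R,8aR)-6,8a-dimethyl-3-(propan-2-yl)-3-(triethylsilyloxy)-1,2,3,3a,4,5,8,8a-octahydroazulen-4-ol
Conditions: LiBH(s-Bu)3 (L-Selectride), THF, −78 to −40 °C; MeOH then H2O
Reagents that add atoms: none
Why: Hydride reduction under steric approach control: the bulky borohydride adds to C6 from the α face, away from the pseudo-axial C1 methyl (syn-axial to the β trajectory) and the C4 silyloxy group, giving the 6β (6R) alcohol; reducing before desilylation avoids retro-aldol cleavage and hydroxyl-directed hydride delivery to the β face.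

Step 13
Reactants: 26 (3R,3aS,4R,8aR)-6,8a-dimethyl-3-(propan-2-yl)-3-(triethylsilyloxy)-1,2,3,3a,4,5,8,8a-octahydroazulen-4-ol
Product: 27 (3R,3aS,4R,8aR)-6,8a-dimethyl-3-(propan-2-yl)-1,2,3,3a,4,5,8,8a-octahydroazulene-3,4-diol (5α-dauc-8-ene-4β,6β-diol)
Conditions: TBAF, THF, rt to 50 °C
Reagents that add atoms: none
Why: Fluoride-mediated desilylation; with the ketone already reduced there is no retro-aldol or β-elimination pathway, and the cis C6 hydroxyl assists removal of the hindered tertiary silyl group.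

Step 14
Reactants: 27 (3R,3aS,4R,8aR)-6,8a-dimethyl-3-(propan-2-yl)-1,2,3,3a,4,5,8,8a-octahydroazulene-3,4-diol; 28 4-(benzyloxy)-3-methoxybenzoic acid
Product: 30 (3R,3aS,4R,8aR)-3-hydroxy-6,8a-dimethyl-3-(propan-2-yl)-1,2,3,3a,4,5,8,8a-octahydroazulen-4-yl 4-(benzyloxy)-3-methoxybenzoate, via acid chloride 29 (not isolated)
Conditions: 28, (COCl)2, DMF (cat.), CH2Cl2, 0 °C to rt, concentrate; then 27, Et3N, DMAP, CH2Cl2, 40 °C
Reagents that add atoms: 4-(benzyloxy)-3-methoxybenzoic acid, COc1cc(C(=O)O)ccc1OCc1ccccc1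
Why: DMAP-catalysed acylation with the acid chloride occurs only at the secondary C6 hydroxyl, because the tertiary C4 hydroxyl flanked by the isopropyl group is inert.

Step 15
Reactants: 30 (3R,3aS,4R,8aR)-3-hydroxy-6,8a-dimethyl-3-(propan-2-yl)-1,2,3,3a,4,5,8,8a-octahydroazulen-4-yl 4-(benzyloxy)-3-methoxybenzoate; 31 3-chloroperoxybenzoic acid
Product: 32 (1R,4R,5S,6R,8R,9S)-8α,9α-epoxy-4β-hydroxydaucan-6β-yl 4-(benzyloxy)-3-methoxybenzoate
Conditions: mCPBA, NaHCO3, CH2Cl2, 0 °C
Reagents that add atoms: 3-chloroperoxybenzoic acid, OOC(=O)c1cccc(Cl)c1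
Why: Prilezhaev epoxidation of the trisubstituted alkene from the α face, opposite to the pseudo-axial C1 methyl and the axial 6β-acyloxy group, gives the 8α,9α-epoxide (8R,9S); the C6 hydroxyl is acylated first so that no homoallylic OH can steer the peracid to the β face.

Step 16
Reactants: 32 (1R,4R,5S,6R,8R,9S)-8α,9α-epoxy-4β-hydroxydaucan-6β-yl 4-(benzyloxy)-3-methoxybenzoate
Product: 33 (1R,4R,5S,6R,8R,9S)-8α,9α-epoxy-4β-hydroxydaucan-6β-yl 4-hydroxy-3-methoxybenzoate (target)
Conditions: H2 (1 atm), Pd/C (10 wt %), EtOAc, rt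
Reagents that add atoms: none
Why: Hydrogenolysis of the aryl benzyl ether over palladium is neutral and should leave the isolated trisubstituted epoxide, the ester and the tertiary alcohol untouched.

## Compound list

1 | 2,5-dimethylphenol | Cc1ccc(C)c(O)c1 | starting material
2 | tert-butyldimethylsilyl chloride | CC(C)(C)[Si](C)(C)Cl | starting material
3 | tert-butyl(2,5-dimethylphenoxy)dimethylsilane | Cc1ccc(C)c(O[Si](C)(C)C(C)(C)C)c1 | intermediate
4 | tert-butyl[(2,5-dimethylcyclohexa-1,4-dien-1-yl)oxy]dimethylsilane | CC1=CCC(C)=C(O[Si](C)(C)C(C)(C)C)C1 | intermediate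
5 | diiodomethane | ICI | starting material
6 | racemic tert-butyl[(3,6-dimethylbicyclo[4.1.0]hept-3-en-1-yl)oxy]dimethylsilane | CC1=CCC2(C)CC2(O[Si](C)(C)C(C)(C)C)C1 | intermediate
7 | racemic 3-chloro-3,6-dimethylcyclohept-5-en-1-one (not isolated) | CC1=CCC(C)(Cl)CC(=O)C1 | intermediate
8 | 3,6-dimethylcyclohepta-2,5-dien-1-one | CC1=CCC(C)=CC(=O)C1 | intermediate
9 | methyl 4-methyl-3-oxopentanoate | COC(=O)CC(=O)C(C)C | starting material
10 | methyl (3R)-3-hydroxy-4-methylpentanoate | COC(=O)C[C@@H](O)C(C)C | intermediate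
11 | chlorotriethylsilane | CC[Si](CC)(CC)Cl | starting material
12 | methyl (3R)-4-methyl-3-(triethylsilyloxy)pentanoate | COC(=O)C[C@@H](O[Si](CC)(CC)CC)C(C)C | intermediate
13 | (3R)-4-methyl-3-(triethylsilyloxy)pentan-1-ol | OCC[C@@H](O[Si](CC)(CC)CC)C(C)C | intermediate
14 | carbon tetrabromide | BrC(Br)(Br)Br | starting material
15 | {[(3R)-1-bromo-4-methylpentan-3-yl]oxy}triethylsilane | BrCC[C@@H](O[Si](CC)(CC)CC)C(C)C | intermediate
16 | chlorotrimethylsilane | C[Si](C)(C)Cl | starting material
17 | [(3R)-4-methyl-3-(triethylsilyloxy)pentyl]magnesium bromide (not isolated) | Br[Mg]CC[C@@H](O[Si](CC)(CC)CC)C(C)C | intermediate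
18 | bromomagnesium (3R)-3,6-dimethyl-3-[(3R)-4-methyl-3-(triethylsilyloxy)pentyl]cyclohepta-1,5-dien-1-olate (not isolated) | CC1=CC[C@@](C)(CC[C@@H](O[Si](CC)(CC)CC)C(C)C)C=C(O[Mg]Br)C1 | intermediate
19 | trimethyl({(3R)-3,6-dimethyl-3-[(3R)-4-methyl-3-(triethylsilyloxy)pentyl]cyclohepta-1,5-dien-1-yl}oxy)silane | CC1=CC[C@@](C)(CC[C@@H](O[Si](CC)(CC)CC)C(C)C)C=C(O[Si](C)(C)C)C1 | intermediate
20 | 2,2,2-trifluoroethyl trifluoroacetate | FC(F)(F)COC(=O)C(F)(F)F | starting material
21 | 4-acetamidobenzenesulfonyl azide | CC(=O)Nc1ccc(cc1)S(=O)(=O)N=[N+]=[N-] | starting material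
22 | lithium (3R)-3,6-dimethyl-3-[(3R)-4-methyl-3-(triethylsilyloxy)pentyl]cyclohepta-1,5-dien-1-olate (not isolated) | CC1=CC[C@@](C)(CC[C@@H](O[Si](CC)(CC)CC)C(C)C)C=C(O[Li])C1 | intermediate
23 | (3R)-3,6-dimethyl-3-[(3R)-4-methyl-3-(triethylsilyloxy)pentyl]-2-(trifluoroacetyl)cyclohept-5-en-1-one, C2 epimers and enol form (not isolated) | CC1=CC[C@@](C)(CC[C@@H](O[Si](CC)(CC)CC)C(C)C)C(C(=O)C(F)(F)F)C(=O)C1 | intermediate
24 | (3R)-2-diazo-3,6-dimethyl-3-[(3R)-4-methyl-3-(triethylsilyloxy)pentyl]cyclohept-5-en-1-one (key-step precursor) | CC1=CC[C@@](C)(CC[C@@H](O[Si](CC)(CC)CC)C(C)C)C(=[N+]=[N-])C(=O)C1 | intermediate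
25 | (3R,3aR,8aR)-6,8a-dimethyl-3-(propan-2-yl)-3-(triethylsilyloxy)-2,3,3a,5,8,8a-hexahydroazulen-4(1H)-one (key-step product) | O=C1CC(C)=CC[C@@]2(C)CC[C@@](O[Si](CC)(CC)CC)(C(C)C)[C@H]12 | intermediate
26 | (3R,3aS,4R,8aR)-6,8a-dimethyl-3-(propan-2-yl)-3-(triethylsilyloxy)-1,2,3,3a,4,5,8,8a-octahydroazulen-4-ol | O[C@@H]1CC(C)=CC[C@@]2(C)CC[C@@](O[Si](CC)(CC)CC)(C(C)C)[C@H]12 | intermediate
27 | (3R,3aS,4R,8aR)-6,8a-dimethyl-3-(propan-2-yl)-1,2,3,3a,4,5,8,8a-octahydroazulene-3,4-diol | O[C@@H]1CC(C)=CC[C@@]2(C)CC[C@@](O)(C(C)C)[C@H]12 | intermediate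
28 | 4-(benzyloxy)-3-methoxybenzoic acid | COc1cc(C(=O)O)ccc1OCc1ccccc1 | starting material
29 | 4-(benzyloxy)-3-methoxybenzoyl chloride (not isolated) | COc1cc(C(Cl)=O)ccc1OCc1ccccc1 | intermediate
30 | (3R,3aS,4R,8aR)-3-hydroxy-6,8a-dimethyl-3-(propan-2-yl)-1,2,3,3a,4,5,8,8a-octahydroazulen-4-yl 4-(benzyloxy)-3-methoxybenzoate | COc1cc(C(=O)O[C@@H]2CC(C)=CC[C@@]3(C)CC[C@@](O)(C(C)C)[C@H]23)ccc1OCc1ccccc1 | intermediate
31 | 3-chloroperoxybenzoic acid | OOC(=O)c1cccc(Cl)c1 | starting material
32 | (1R,4R,5S,6R,8R,9S)-8α,9α-epoxy-4β-hydroxydaucan-6β-yl 4-(benzyloxy)-3-methoxybenzoate | COc1cc(C(=O)O[C@@H]2C[C@@]3(C)O[C@H]3C[C@@]3(C)CC[C@@](O)(C(C)C)[C@H]23)ccc1OCc1ccccc1 | intermediate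
33 | (1R,4R,5S,6R,8R,9S)-8α,9α-epoxy-4β-hydroxydaucan-6β-yl 4-hydroxy-3-methoxybenzoate | COc1cc(C(=O)O[C@@H]2C[C@@]3(C)O[C@H]3C[C@@]3(C)CC[C@@](O)(C(C)C)[C@H]23)ccc1O | target

## Step count and risks

Total steps: 16. Longest linear sequence: 12 (steps 1–4 or 5–8, then 9–16).

**Step 11 (C–H insertion).** The ring may close with the wrong sense at C5 (cis fusion), or the carbene may be diverted by 1,2-alkyl shift, attack on the silyl ether oxygen or insertion at the isopropyl methine. The fallback makes the C4–C5 bond by an aldol-type closure. It sets out from silyl enol ether 19 and comes back at diol 27.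
- NBS (THF, −78 °C) brominates 19 regiospecifically at C5 to give (3R)-2-bromo-3,6-dimethyl-3-[(3R)-4-methyl-3-(triethylsilyloxy)pentyl]cyclohept-5-en-1-one F1.
- HF·pyridine (THF, 0 °C) frees the carbinol to give (3R)-2-bromo-3-[(3R)-3-hydroxy-4-methylpentyl]-3,6-dimethylcyclohept-5-en-1-one F2.
- Dess–Martin periodinane (NaHCO3, CH2Cl2) gives (3R)-2-bromo-3,6-dimethyl-3-(4-methyl-3-oxopentyl)cyclohept-5-en-1-one F3.
- SmI2 (2.2 equiv, THF, −78 °C) reduces the C–Br bond to the samarium enolate at C5, which adds to the side-chain ketone in a chelated intramolecular Reformatsky-type aldol reaction. The product should be (3R,3aR,8aR)-3-hydroxy-6,8a-dimethyl-3-(propan-2-yl)-2,3,3a,5,8,8a-hexahydroazulen-4(1H)-one F4. The chelate holds O4 cis to C6, the aldolate can settle to the trans-fused isomer without base, and C4 is made anew here.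
- Narasaka–Prasad reduction (Et2BOMe, NaBH4, THF/MeOH, −78 °C), with external hydride adding anti to the C1 methyl, gives 27.

**Step 9 (conjugate addition).** The basic Grignard reagent may enolise the doubly activated methylenes of the skipped dienone, the C5=C6 double bond may drift into conjugation, or facial selectivity may be insufficient. The fallback uses a non-basic diorganozinc nucleophile. It sets out from bromide 15 and dienone 8 and comes back at 19.
- Mg, then ZnCl2 (0.5 equiv), with magnesium salts precipitated by 1,4-dioxane, converts 15 into bis[(3R)-4-methyl-3-(triethylsilyloxy)pentyl]zinc F5.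
- Copper-catalysed asymmetric conjugate addition of this dialkylzinc to 8 (Cu(OTf)2 with a chiral NHC ligand generated from its imidazolinium salt, Et2O, −30 °C) gives the zinc enolate [(3R)-4-methyl-3-(triethylsilyloxy)pentyl]zinc (3R)-3,6-dimethyl-3-[(3R)-4-methyl-3-(triethylsilyloxy)pentyl]cyclohepta-1,5-dien-1-olate F6.
- Silylation in the same flask with TMSOTf gives 19.

**Step 10 (diazo installation).** C-acylation or diazo transfer at the neopentyl C5 may be slow, and proton exchange of the lithium enolate may erode the regiochemistry. The fallback introduces nitrogen as an oxime. It sets out from 19 and comes back at 24.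
- Nitrosation of the silyl enol ether with nitrosyl chloride (CH2Cl2, −20 °C) gives, regiospecifically at C5, (3R)-2-(hydroxyimino)-3,6-dimethyl-3-[(3R)-4-methyl-3-(triethylsilyloxy)pentyl]cyclohept-5-en-1-one F7.
- The Forster reaction with chloramine (from NH4OH and NaOCl, aq. NaOH, 0 °C) converts this α-oximino ketone into diazo ketone 24.

## Further compounds

F1 | step 11 | (3R)-2-bromo-3,6-dimethyl-3-[(3R)-4-methyl-3-(triethylsilyloxy)pentyl]cyclohept-5-en-1-one | CC1=CC[C@@](C)(CC[C@@H](O[Si](CC)(CC)CC)C(C)C)C(Br)C(=O)C1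
F2 | step 11 | (3R)-2-bromo-3-[(3R)-3-hydroxy-4-methylpentyl]-3,6-dimethylcyclohept-5-en-1-one | CC1=CC[C@@](C)(CC[C@@H](O)C(C)C)C(Br)C(=O)C1
F3 | step 11 | (3R)-2-bromo-3,6-dimethyl-3-(4-methyl-3-oxopentyl)cyclohept-5-en-1-one | CC1=CC[C@@](C)(CCC(=O)C(C)C)C(Br)C(=O)C1
F4 | step 11 | (3R,3aR,8aR)-3-hydroxy-6,8a-dimethyl-3-(propan-2-yl)-2,3,3a,5,8,8a-hexahydroazulen-4(1H)-one | O=C1CC(C)=CC[C@@]2(C)CC[C@@](O)(C(C)C)[C@H]12
F5 | step 9 | bis[(3R)-4-methyl-3-(triethylsilyloxy)pentyl]zinc | CC(C)[C@H](O[Si](CC)(CC)CC)CC[Zn]CC[C@@H](O[Si](CC)(CC)CC)C(C)C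
F6 | step 9 | [(3R)-4-methyl-3-(triethylsilyloxy)pentyl]zinc (3R)-3,6-dimethyl-3-[(3R)-4-methyl-3-(triethylsilyloxy)pentyl]cyclohepta-1,5-dien-1-olate | CC1=CC[C@@](C)(CC[C@@H](O[Si](CC)(CC)CC)C(C)C)C=C(O[Zn]CC[C@@H](O[Si](CC)(CC)CC)C(C)C)C1
F7 | step 10 | (3R)-2-(hydroxyimino)-3,6-dimethyl-3-[(3R)-4-methyl-3-(triethylsilyloxy)pentyl]cyclohept-5-en-1-one | CC1=CC[C@@](C)(CC[C@@H](O[Si](CC)(CC)CC)C(C)C)C(=NO)C(=O)C1
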